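The ring numbering is C1 on the CH2 hinge, Br on C2, C3 and C6, and O on C4 and C5, with primes for the second ring. With the four phenols masked as methyl ethers, the retrosynthesis cuts C1–C6 and C2–C3 of ring A and C1'–C6' and C2'–C3' of ring B.
Enabling feature: the arc C3–C4–C5–C6 reads Br, O, O, Br from either end, so it is a mirror-symmetric four-carbon diene, supplied as 2,5-dibromo-3,4-dimethoxythiophene 1,1-dioxide with SO2 as a traceless bridge. The pair C1–C2 (CH2, Br) is a bromoalkyne, and C2–C1–CH2–C1'–C2' is one skipped C5 diyne brominated at both ends.
Forward order: the C5 chain is joined first by a C2 + C3 copper coupling and both termini are then brominated, while the diene is made in two steps from 3,4-dimethoxythiophene. Ring A and then ring B arise in one flask by [4+2] cycloaddition and SO2 loss, and BBr3 finally frees both catechols.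
Stereochemistry: nothing has to be set, because the target has no stereocentre and is achiral. The bridgehead stereocentres of the transient cycloadducts disappear on aromatisation.
Key step: step 5

Remark: the target SMILES carries no stereodescriptor and the molecule has neither a stereocentre nor a configurationally stable axis, so the compound drawn is the only stereoisomer to be made.

Step 1
Reactants: 1 trimethylsilylacetylene; 2 propargyl bromide (3-bromoprop-1-yne)
Product: 4 1-(trimethylsilyl)penta-1,4-diyne, via (trimethylsilylethynyl)magnesium bromide 3 (not isolated)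
Conditions: EtMgBr (1.0 equiv), THF, 0 °C → rt; CuCl (5 mol %), then 2 (1.1 equiv), THF, 50 °C; aq NH4Cl
Reagents that add atoms: ethylmagnesium bromide, CC[Mg]Br (its Mg and Br stand only in intermediate 3; none of its atoms remain in 4)
Why: Copper-catalysed SN2 alkynylation of a propargylic halide by an alkynyl Grignard reagent is the standard way to skipped 1,4-diynes, the silyl cap leaves only one terminus of 1 free to couple, and the mildly acidic quench avoids a base-induced shift of the C3 methylene to an allene.

Step 2
Reactants: 4 1-(trimethylsilyl)penta-1,4-diyne; 5 N-bromosuccinimide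
Product: 7 1,5-dibromopenta-1,4-diyne, via 1-bromo-5-(trimethylsilyl)penta-1,4-diyne 6 (not isolated)
Conditions: NBS (2.3 equiv), AgNO3 (0.3 equiv), acetone, 0 °C → rt, dark; pentane/H2O work-up, exchanged into PhMe without drying down and used at once
Reagents that add atoms: N-bromosuccinimide (5), O=C1CCC(=O)N1Br
Why: Silver-catalysed electrophilic bromination with NBS turns a terminal alkyne (through its silver acetylide) and an alkynylsilane (bromodesilylation) alike into 1-bromoalkynes under near-neutral conditions, so both ends of 4 should be capped in one flask without touching the doubly propargylic CH2.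

Step 3
Reactants: 8 3,4-dimethoxythiophene; 5 N-bromosuccinimide
Product: 10 2,5-dibromo-3,4-dimethoxythiophene, via 2-bromo-3,4-dimethoxythiophene 9 (not isolated)
Conditions: NBS (2.05 equiv), CHCl3–AcOH (1:1), 0 °C, dark; used at once
Reagents that add atoms: N-bromosuccinimide (5), O=C1CCC(=O)N1Br
Why: This is an electrophilic aromatic substitution in which C2 and C5 are the only free ring positions and are activated by sulfur and by the neighbouring methoxy groups, so two equivalents of NBS should brominate them in turn at low temperature.

Step 4
Reactants: 10 2,5-dibromo-3,4-dimethoxythiophene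
Product: 12 2,5-dibromo-3,4-dimethoxythiophene 1,1-dioxide, via 2,5-dibromo-3,4-dimethoxythiophene 1-oxide 11 (not isolated)
Conditions: mCPBA (3.5 equiv), CH2Cl2, 0 °C → rt, dark
Reagents that add atoms: 3-chloroperbenzoic acid (mCPBA), O=C(OO)c1cccc(Cl)c1
Why: Peracid S-oxidation is the standard preparation of 2,5-dihalo-3,4-disubstituted thiophene 1,1-dioxides; the slow, dearomatising first oxygen transfer is followed by a fast second one, and the two α-bromines shield sulfoxide 11 and sulfone 12 from Diels–Alder self-dimerisation.

Step 5
Reactants: 7 1,5-dibromopenta-1,4-diyne; 12 2,5-dibromo-3,4-dimethoxythiophene 1,1-dioxide (two molecules enter the product)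
Product: 16 bis(2,3,6-tribromo-4,5-dimethoxyphenyl)methane, via bridged sulfone monoadduct 13 (not isolated), via monoannulated bromoalkyne 14 (not isolated), via second bridged sulfone adduct 15 (not isolated)
Conditions: 7 (PhMe solution) added slowly to 12 (2.6 equiv), BHT (cat.), PhCl, 120 °C, slow Ar sweep, dark
Reagents that add atoms: none
Why: Proposed new method: S-oxidation has cancelled the thiophene aromaticity, so 12 is a locked s-cis diene that should add suprafacially across one C≡C of 7 in a concerted [4π+2π] Diels–Alder reaction to give the 7-thiabicyclo[2.2.1]hepta-2,5-diene 7,7-dioxide 13, which expels SO2 cheletropically and lands directly on arene 14, after which the same two events at the remaining bromoalkyne (via 15) give 16 without any oxidant. The closest known reaction type is the cycloaddition/SO2 extrusion of tetrahalo- and 2,5-dihalothiophene 1,1-dioxides with alkynes to polyhalobenzenes, backed by the CO-extruding benzannulation of 1-bromoalkynes with cyclopentadienones; what has not been shown is a 1-bromoalkyne as partner of a thiophene dioxide, a 3,4-dialkoxy diene and the twofold version on a skipped diyne. Each of the two benzene rings closes by an intermolecular [4+2] annulation in which the diene carbons become C3–C6 and the alkyne carbons C1–C2, so that C1–C6 and C2–C3 form together and no exo/endo chain-cyclisation mode is involved. No stereocentre survives, because the bridgehead carbons of 13 and 15 become planar ring atoms when SO2 leaves. Regioselectivity is not required, since 12 has a mirror plane through S and the midpoint of C3–C4 and both orientations of the alkyne give the same ring; what is required is chemoselectivity for cross-cycloaddition over self-dimerisation of 12 and thermal decay of 7, which the bromines on the diene termini, the excess of 12, the slow addition of 7 and the neutral, base-free, radical-inhibited medium are meant to secure. Electronically the sulfonyl group and the two bromines lower the diene LUMO while the bromine lone pairs and the alkyl arm raise the alkyne HOMO (inverse-demand pairing), and the rod-shaped alkyne brings little bulk to the hindered diene termini.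

Step 6
Reactants: 16 bis(2,3,6-tribromo-4,5-dimethoxyphenyl)methane
Product: 18 bis(2,3,6-tribromo-4,5-dihydroxyphenyl)methane (CNP0355047.0), via bis(bromobenzodioxaborole) 17 (not isolated)
Conditions: BBr3 (8 equiv), CH2Cl2, −78 °C → rt, Ar; then degassed ice-water
Reagents that add atoms: boron tribromide, BrB(Br)Br (its B and Br stand only in intermediate 17; none of its atoms remain in 18)
Why: Lewis-acid ether cleavage with BBr3 (O-coordination, then SN2 attack of bromide on methyl) is the standard last step for polybrominated catechols, leaves the aryl bromides and the diarylmethane hinge untouched, and passes through the cyclic bromoboronate 17 that water hydrolyses, while argon and the acidic quench guard the catechols against oxidation to o-quinones.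

Compound list
1 | trimethylsilylacetylene | C[Si](C)(C)C#C | starting material
2 | propargyl bromide | BrCC#C | starting material
3 | (trimethylsilylethynyl)magnesium bromide | C[Si](C)(C)C#C[Mg]Br | intermediate
4 | 1-(trimethylsilyl)penta-1,4-diyne | C[Si](C)(C)C#CCC#C | intermediate
5 | N-bromosuccinimide | O=C1CCC(=O)N1Br | starting material
6 | 1-bromo-5-(trimethylsilyl)penta-1,4-diyne | C[Si](C)(C)C#CCC#CBr | intermediate
7 | 1,5-dibromopenta-1,4-diyne | BrC#CCC#CBr | intermediate
8 | 3,4-dimethoxythiophene | COc1cscc1OC | starting material
9 | 2-bromo-3,4-dimethoxythiophene | COc1csc(Br)c1OC | intermediate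
10 | 2,5-dibromo-3,4-dimethoxythiophene | COc1c(Br)sc(Br)c1OC | intermediate
11 | 2,5-dibromo-3,4-dimethoxythiophene 1-oxide | COC1=C(Br)S(=O)C(Br)=C1OC | intermediate
12 | 2,5-dibromo-3,4-dimethoxythiophene 1,1-dioxide | COC1=C(Br)S(=O)(=O)C(Br)=C1OC | intermediate
13 | 1,2,4-tribromo-3-(3-bromoprop-2-yn-1-yl)-5,6-dimethoxy-7-thiabicyclo[2.2.1]hepta-2,5-diene 7,7-dioxide (racemic, transient) | COC1=C(OC)C2(Br)C(Br)=C(CC#CBr)C1(Br)S2(=O)=O | intermediate
14 | 1,2,4-tribromo-3-(3-bromoprop-2-yn-1-yl)-5,6-dimethoxybenzene | COc1c(OC)c(Br)c(CC#CBr)c(Br)c1Br | intermediate
15 | 1,2,4-tribromo-5,6-dimethoxy-3-[(2,3,6-tribromo-4,5-dimethoxyphenyl)methyl]-7-thiabicyclo[2.2.1]hepta-2,5-diene 7,7-dioxide (racemic, transient) | COC1=C(OC)C2(Br)C(Br)=C(Cc3c(Br)c(OC)c(OC)c(Br)c3Br)C1(Br)S2(=O)=O | intermediate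
16 | bis(2,3,6-tribromo-4,5-dimethoxyphenyl)methane | COc1c(OC)c(Br)c(Cc2c(Br)c(OC)c(OC)c(Br)c2Br)c(Br)c1Br | intermediate
17 | bis(2,4,6,7-tetrabromo-1,3,2-benzodioxaborol-5-yl)methane | BrB1Oc2c(O1)c(Br)c(Cc1c(Br)c3OB(Br)Oc3c(Br)c1Br)c(Br)c2Br | intermediate
18 | bis(2,3,6-tribromo-4,5-dihydroxyphenyl)methane (achiral) | Oc1c(O)c(Br)c(Cc2c(Br)c(O)c(O)c(Br)c2Br)c(Br)c1Br | target

Total step count: 6.
Longest linear sequence: 4 steps (1 → 2 → 5 → 6, or equally 3 → 4 → 5 → 6).

Steps most likely to fail

Step 5.
- **Risk:** The cycloaddition may be too slow at temperatures the skipped dibromodiyne tolerates. Thermal decay of the diyne, self-dimerisation of the diene or a stall after the first annulation could then take over.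
- **Fallback:** It uses known chemistry, sets out from 12 and comes back at 16.
- **Route:** Halogenated thiophene 1,1-dioxides add readily to unactivated terminal alkenes, so 12 (2.5 equiv) would be heated with commercial penta-1,4-diene in a sealed tube (PhMe, 80–100 °C). The first cycloaddition with SO2 loss should give 1,4-dibromo-2,3-dimethoxy-5-(prop-2-en-1-yl)cyclohexa-1,3-diene F1. The second should give bis(2,5-dibromo-3,4-dimethoxycyclohexa-2,4-dien-1-yl)methane F2, a stereoisomer mixture of no consequence.
- **Aromatisation and bromination:** Dehydrogenation with DDQ (PhMe, reflux) should give bis(2,5-dibromo-3,4-dimethoxyphenyl)methane F3, whose single free position in each ring (C2) lies para to the C5 methoxy group. Electrophilic bromination (Br2, cat. Fe, AcOH/CH2Cl2) fills it and gives 16.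
- **Trade-off:** The same four ring bonds are still made by cycloaddition. The cost is two more steps and a late bromination beside the hinge.

Step 4.
- **Risk:** Oxygen transfer to sulfur may be outrun by attack of the peracid on the electron-rich ring carbons, or by loss of bromine and polymerisation of the labile dibromide before it is oxidised.
- **Fallback:** It sets out from 8 and comes back at 12, moving the bromination behind the oxidation.
- **Route:** Double lithiation (n-BuLi, TMEDA, THF) gives 2,5-dilithio-3,4-dimethoxythiophene F4. Quenching with Me3SiCl gives 3,4-dimethoxy-2,5-bis(trimethylsilyl)thiophene F5, a stable and more easily S-oxidised thiophene. mCPBA then gives 3,4-dimethoxy-2,5-bis(trimethylsilyl)thiophene 1,1-dioxide F6.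
- **Final bromination:** Ipso-bromodesilylation with Br2/AgBF4 in CH2Cl2 should deliver 12. It is helped by the enol-ether polarisation of each C=C toward the silylated carbon.

Step 2.
- **Risk:** The doubly brominated skipped diyne may decompose or undergo prototropic isomerisation during bromination, solvent exchange and handling.
- **Fallback:** It sets out from 4 and comes back at 14, so 7 is never made and the two rings are built one at a time.
- **Route:** One equivalent of NBS with catalytic AgNO3 for a short time brominates only the terminal C–H, and 6 is isolated. Heating 6 with 12 under the conditions of step 5 should engage the slimmer bromoalkyne end and give trimethyl[3-(2,3,6-tribromo-4,5-dimethoxyphenyl)prop-1-yn-1-yl]silane F7. NBS/AgNO3 then exchanges silicon for bromine to give 14, which takes up the second molecule of 12 as in step 5.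

Further compounds
F1 | step 5 | 1,4-dibromo-2,3-dimethoxy-5-(prop-2-en-1-yl)cyclohexa-1,3-diene (racemic) | COC1=C(Br)CC(CC=C)C(Br)=C1OC
F2 | step 5 | bis(2,5-dibromo-3,4-dimethoxycyclohexa-2,4-dien-1-yl)methane (mixture of stereoisomers) | COC1=C(Br)CC(CC2CC(Br)=C(OC)C(OC)=C2Br)C(Br)=C1OC
F3 | step 5 | bis(2,5-dibromo-3,4-dimethoxyphenyl)methane | COc1c(Br)cc(Cc2cc(Br)c(OC)c(OC)c2Br)c(Br)c1OC
F4 | step 4 | 2,5-dilithio-3,4-dimethoxythiophene | COc1c([Li])sc([Li])c1OC
F5 | step 4 | 3,4-dimethoxy-2,5-bis(trimethylsilyl)thiophene | COc1c([Si](C)(C)C)sc([Si](C)(C)C)c1OC
F6 | step 4 | 3,4-dimethoxy-2,5-bis(trimethylsilyl)thiophene 1,1-dioxide | COC1=C([Si](C)(C)C)S(=O)(=O)C([Si](C)(C)C)=C1OC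
F7 | step 2 | trimethyl[3-(2,3,6-tribromo-4,5-dimethoxyphenyl)prop-1-yn-1-yl]silane | COc1c(OC)c(Br)c(CC#C[Si](C)(C)C)c(Br)c1Br
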